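**Analysis of the target**

The target is a C20 dibromo tetrol in which a trans-fused decalin (rings A and B) carries a cyclopentane (ring C) on a tertiary carbinol carbon. The decalin is numbered C1 to C8a (C2 the carbinol bearing ring C, C4a the methyl-bearing and C8a the hydroxyl-bearing fusion carbons, C5 the CHBr, C8 the methyl carbinol; ring A holds C1–C4, ring B C5–C8). Ring C is numbered C1' (quaternary, bonded to C2), C2' (CMe2), C3' (CHBr), C4' and C5' (CHOH). There are eight stereocentres, (2S,4aR,5R,8S,8aS) and (1'S,3'S,5'R): the axial C4a methyl and the axial C8a hydroxyl are trans, the C8 and C8a hydroxyls are trans-diaxial, the C2 hydroxyl is axial and syn to the C8a hydroxyl so that ring C is equatorial, and the C5 bromide is equatorial and cis to the angular methyl; on ring C the bromide, the hydroxyl and the C1'–C2 bond all lie on one face. Five stereocentres are fully substituted, and C2', C1' and C2 form a run of three contiguous fully substituted carbons. Both C–Br bonds are secondary and neopentyl (next to C4a and to C2'), so neither can be counted on from SN2 displacement and neither tolerates tin hydrides or dissolving metals; three of the four alcohols are tertiary, and the β-hydroxy ketone through which ring C passes can suffer retro-aldol cleavage. The difficulty is to combine these crowded centres with two halides that have to be installed by cationic rather than substitutive chemistry. The strategy rests on rings A and B: they share the C4a–C8a bond and the equatorial C5 bromide is antiperiplanar to it, which is the arrangement left when a bromonium ion on a C4a=C5 olefin is opened across a ten-membered ring by the C8=C8a olefin of a cyclodeca-1,5-diene.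

**Retrosynthetic reasoning**

C8–O and C8a–O. Target 31 is cut at the C8 hydroxyl to the α-epoxide 30, and 30 at its oxygen to the tetrasubstituted olefin 29. A trans-diaxial vicinal diol is the normal outcome of acid hydrolysis of an epoxide on a rigid ring, and the axial C2 hydroxyl of 29 sits where it can steer the oxidant to the α face. Olefin 29 is the diol released from acetonide 28. Forward, the epoxidation has to fix C8a and the hydrolysis has to invert C8.

C4a–C8a and C5–Br (key disconnection). Octalin 28 is opened to the ten-membered (E,E)-diene 27 by removing the C4a–C8a bond and the C5 bromine together. This cut is chosen because it is the only one that takes away a ring bond and a neopentyl C–Br bond in one operation: one new C–C bond closes both six-membered rings. Forward, a bromonium donor must pick the C4a=C5 olefin, the ring must fold as a crossed chair–chair with ring C equatorial, and the C8 cation must lose a proton.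

C2–O protection and C1–C2. Acetonide 27 comes from diol 25 and 2,2-dimethoxypropane 26; both oxygens must be masked or they would capture the bromonium ion. Diol 25 comes from silyl ether 24, and the ring of 24 is opened at C1–C2 to the keto allylic chloride 22. That bond is chosen because C2 is the only carbon of the large ring that can be an electrophile (a ketone) while C1 is allylic. Forward, an allyl–metal species must react at its α-carbon, keep the olefin geometry and add to the correct face of the ketone.

C3–C4. Chloride 22 goes back through alcohol 20 and acetate 19 to methyl ketone 14 and the allylic bromide 17. The methyl group of 14 is its only enolisable position, so the enolate alkylation is unambiguous. Bromide 17 is two steps from geranyl acetate 15 through 16, which supplies both (E)-olefins ready-made.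

Ring C oxygen and quaternary carbon. Ketone 14 is the silyl ether of 13; 13 comes from diketone 12 by reduction at C5', and 12 from 10 by methylation at C1'. These two bonds are made in this order because every reagent approaches ring C anti to the C3' bromide: a methyl electrophile then leaves the acetyl group cis to bromine, and hydride leaves the hydroxyl cis to both.

Carbonyl transposition. Diketone 10 is traced through aldol 9 and enone 7 to vinyl triflate 5 and then to bromo ketone 3. The ketone carbon of 3 becomes C1' and its α-carbon becomes C5', so the sequence moves the oxygen one carbon along while attaching the acetyl group.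

C3'–Br and the gem-dimethyl group. Bromo ketone 3 is cut at C–Br and at one methyl of C2' to the tertiary allylic alcohol 2, which comes from enone 1 by enantioselective methyl addition. A bromonium-triggered 1,2-methyl shift makes the neopentyl C–Br bond without substitution and carries the carbinol configuration to C3', the only absolute stereocentre that has to be bought from a catalyst.

**Alternatives that were turned down**

Alternative 1: The disconnection is the C3'–C4' bond of ring C. In the forward sense a carbenoid generated at C4' with Rh2(OAc)4 inserts into a C–H bond of the silyloxymethyl carbon C3' and closes ring C as cyclopentanone A1. In its favour, five-membered C–H insertion next to oxygen is dependable, and the C1' quaternary centre can be set beforehand in an open chain under auxiliary or catalyst control. On that point it is stronger than the route chosen here, where C1' is set by substrate control in step 7. Against it, C3' arrives as a silyl ether on the face opposite to the one bromine must occupy, so the C–Br bond has to be made by SN2 inversion at a secondary carbon next to CMe2, where elimination and methyl shift compete. The key step also builds only one ring and leaves the decalin, with its second neopentyl bromide and its trans-diaxial diol, to stepwise work. The chosen strategy makes both neopentyl C–Br bonds by bromonium chemistry and spends its key step on two rings and the C4a/C5 pair.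

Alternative 2: The disconnection is the C1'–C5' bond together with the C5'–O–C2 acyl bond. Forward, an ammonium enolate formed at C1' from an activated acid and O-trimethylsilylquinidine adds to the C5' aldehyde and the alkoxide closes the cis-fused β-lactone A2. In its favour, one catalytic step sets C1' and C5' with the cis relationship the target needs, and the lactone carbonyl is C2 itself, so the C3 chain could be attached by acyl substitution. On control of C1'/C5' and on step count to the C2 ketone this is stronger than steps 3–8 here. Against it, the aldol step has to form a quaternary carbon next to CMe2 while the catalyst overrides the resident C3' centre. C3' is again an ether of the wrong configuration and needs the same doubtful inversion to bromide. Opening a β-lactone with a hard carbon nucleophile competes with alkyl C–O cleavage and over-addition. Rings A and B are not addressed. The chosen route gives up catalyst control at C1' but never needs a substitution at a neopentyl carbon.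

Alternative 3: The disconnection is the C1'–C2' bond, formed by ring contraction of a six-membered ring from which the acetyl carbon is pushed out. Forward, TiCl4 opens a C1'–C5' epoxide at C1' and C2' migrates from the silyloxy carbon, giving β-hydroxy ketone A3, which is the same compound as 13. In its favour, the bromide can come from a chair-controlled bromocyclisation, the shift sets C1' and C5' stereospecifically, and the product is exactly the ketone needed in step 9; if its substrate were in hand it would be shorter than steps 1–8. Against it, contraction requires the silyloxy group trans to the epoxide and the epoxide cis to the equatorial bromide. That means oxygen delivery to the ring face shielded by the axial methyl of CMe2, and the carbinol epimer opposite to the one that axial addition to the enone gives; otherwise methyl migrates or the hydroxyl ends trans to bromine. An enantioselective bromocyclisation of a simple geranyl-type diene is also not a general reaction. As a strategy it again leaves the decalin open. The chosen route reaches 13 by steps whose facial sense follows the resident bromide and puts the key step on the decalin.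

Key step: step 18

Assumption: BDSB, the chiral bis(sulfonamide) diol ligand, tributyl(1-ethoxyvinyl)stannane, LDA and the usual bases and oxidants are taken as purchasable reagents; active barium is made in the flask.

Step 1
Reactants: 1 2-methylcyclopent-2-en-1-one
Product: 2 (1R)-1,2-dimethylcyclopent-2-en-1-ol
Conditions: Me2Zn, Ti(OiPr)4, bis(sulfonamide) diol ligand from trans-cyclohexane-1,2-diamine (5 mol %), toluene/hexane, rt; aq. NH4Cl
Reagents that add atoms: dimethylzinc, C[Zn]C
Why: Titanium-catalysed enantioselective 1,2-addition of a dialkylzinc to a 2-substituted cycloalkenone gives the tertiary allylic alcohol; the ligand enantiomer is chosen so that methyl is delivered to the face that gives the (R)-carbinol. This is the only step in which absolute configuration is introduced.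

Step 2
Reactants: 2 (1R)-1,2-dimethylcyclopent-2-en-1-ol
Product: 3 (3S)-3-bromo-2,2-dimethylcyclopentan-1-one
Conditions: NBS, CH2Cl2, −20 → 0 °C, dark
Reagents that add atoms: N-bromosuccinimide, O=C1CCC(=O)N1Br
Why: Halonium-induced semipinacol rearrangement of a tertiary allylic alcohol: the bromonium ion on C2=C3 is opened by an anti 1,2-shift of the carbinol methyl, which creates the gem-dimethyl carbon and the ketone and places bromine on a neopentyl carbon without substitution. Because the migrating methyl must be anti to bromine, bromine ends on the face the hydroxyl occupied and the carbinol configuration is relayed to C3 (S).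

Step 3
Reactants: 3 (3S)-3-bromo-2,2-dimethylcyclopentan-1-one
Product: 5 (4S)-4-bromo-5,5-dimethylcyclopent-1-en-1-yl trifluoromethanesulfonate, via lithium enolate 4 (not isolated)
Conditions: LiHMDS, THF, −78 °C; PhNTf2, −78 → 0 °C
Reagents that add atoms: N-phenylbis(trifluoromethanesulfonimide), O=S(=O)(N(c1ccccc1)S(=O)(=O)C(F)(F)F)C(F)(F)F
Why: Enolate O-triflation; deprotonation can occur only at C5 because C2 is quaternary, so the β-bromide cannot be expelled. The bromine-bearing stereocentre is untouched.

Step 4
Reactants: 5 (4S)-4-bromo-5,5-dimethylcyclopent-1-en-1-yl trifluoromethanesulfonate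
Product: 7 1-[(4S)-4-bromo-5,5-dimethylcyclopent-1-en-1-yl]ethan-1-one, via dienyl ether 6 (not isolated)
Conditions: tributyl(1-ethoxyvinyl)stannane, Pd(PPh3)4 (5 mol %), LiCl, THF, 65 °C; then 1 M HCl, rt
Reagents that add atoms: tributyl(1-ethoxyvinyl)stannane, CCCC[Sn](CCCC)(CCCC)C(=C)OCC; water, O
Why: Stille coupling of a vinyl triflate with an α-alkoxyvinyl stannane as acetyl anion equivalent, then hydrolysis of the enol ether to the methyl ketone. The unactivated, hindered secondary bromide should not undergo oxidative addition under these conditions.

Step 5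
Reactants: 7 1-[(4S)-4-bromo-5,5-dimethylcyclopent-1-en-1-yl]ethan-1-one
Product: 9 1-[(1S,3S,5S)-3-bromo-5-hydroxy-2,2-dimethylcyclopentyl]ethan-1-one, via pinacol boronate 8 (not isolated)
Conditions: B2pin2, CuCl (5 mol %), NaOtBu (10 mol %), Xantphos (5 mol %), MeOH, THF, rt; then NaBO3·4H2O, THF/H2O, rt
Reagents that add atoms: bis(pinacolato)diboron, CC1(C)OB(OC1(C)C)B1OC(C)(C)C(C)(C)O1; sodium perborate, [Na+].[Na+].O[B-]1(O)OO[B-](O)(O)OO1
Why: Copper-catalysed conjugate borylation puts boron on the β-carbon (the future C5') and perborate oxidises C–B to C–OH with retention. The two new centres are expected trans to each other (hydroxyl trans to bromine) but both are erased in steps 6 and 7, so their configuration is immaterial.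

Step 6
Reactants: 9 1-[(1S,3S,5S)-3-bromo-5-hydroxy-2,2-dimethylcyclopentyl]ethan-1-one
Product: 10 (4S)-2-acetyl-4-bromo-3,3-dimethylcyclopentan-1-one
Conditions: Dess–Martin periodinane, NaHCO3, CH2Cl2, 0 °C → rt
Reagents that add atoms: none
Why: Dess–Martin oxidation of the aldol to the 2-acylcyclopentanone, which should rest as its enol; the buffered, non-basic conditions avoid loss of HBr from the β-bromo ketone.

Step 7
Reactants: 10 (4S)-2-acetyl-4-bromo-3,3-dimethylcyclopentan-1-one
Product: 12 (2R,4S)-2-acetyl-4-bromo-2,3,3-trimethylcyclopentan-1-one, via sodium enolate 11 (not isolated)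
Conditions: NaH (1.0 equiv), THF/DMF, 0 °C; MeI, 0 °C → rt
Reagents that add atoms: iodomethane, CI
Why: C-Alkylation of a β-diketone enolate with the smallest electrophile builds the C1' quaternary centre next to CMe2. The electrophile should approach the planar enolate anti to the C3' bromine, which puts methyl trans and acetyl cis to bromine. One equivalent of base is used so that the product, which has no acidic C1'–H, is not exposed to base.

Step 8
Reactants: 12 (2R,4S)-2-acetyl-4-bromo-2,3,3-trimethylcyclopentan-1-one
Product: 13 1-[(1S,3S,5R)-3-bromo-5-hydroxy-1,2,2-trimethylcyclopentyl]ethan-1-one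
Conditions: NaBH4, MeOH/CH2Cl2 (1:1), −40 °C
Reagents that add atoms: none
Why: Chemoselective ketone reduction: the ring carbonyl is attacked in preference to the acetyl group, which sits between two quaternary carbons. Hydride should come from the face of the smaller C1' methyl, anti to both the acetyl group and the C3' bromine, so the hydroxyl ends cis to acetyl and to bromine (5R).

Step 9
Reactants: 13 1-[(1S,3S,5R)-3-bromo-5-hydroxy-1,2,2-trimethylcyclopentyl]ethan-1-one
Product: 14 1-[(1S,3S,5R)-3-bromo-5-[(tert-butyldimethylsilyl)oxy]-1,2,2-trimethylcyclopentyl]ethan-1-one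
Conditions: TBSOTf, 2,6-lutidine, CH2Cl2, −78 → 0 °C
Reagents that add atoms: tert-butyldimethylsilyl trifluoromethanesulfonate, CC(C)(C)[Si](C)(C)OS(=O)(=O)C(F)(F)F
Why: Silylation of the hindered secondary alcohol with a silyl triflate. The bulky, weakly coordinating ether blocks retro-aldol cleavage and is meant to suppress chelation in step 15.

Step 10
Reactants: 15 geranyl acetate
Product: 16 (2E,6E)-8-hydroxy-3,7-dimethylocta-2,6-dien-1-yl acetate
Conditions: SeO2 (0.1 equiv), t-BuOOH (70% aq.), salicylic acid (0.1 equiv), CH2Cl2, rt
Reagents that add atoms: tert-butyl hydroperoxide, CC(C)(C)OO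
Why: Selenium dioxide allylic oxidation (ene reaction then [2,3] shift) hydroxylates the (E)-methyl group of the terminal trisubstituted olefin selectively, so the new CH2OH is trans to the chain.

Step 11
Reactants: 16 (2E,6E)-8-hydroxy-3,7-dimethylocta-2,6-dien-1-yl acetate
Product: 17 (2E,6E)-8-bromo-3,7-dimethylocta-2,6-dien-1-yl acetate
Conditions: CBr4, PPh3, CH2Cl2, −20 °C
Reagents that add atoms: carbon tetrabromide, BrC(Br)(Br)Br
Why: Appel bromination of a primary allylic alcohol at low temperature proceeds by direct displacement without allylic transposition; the acetate is untouched.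

Step 12
Reactants: 14 1-[(1S,3S,5R)-3-bromo-5-[(tert-butyldimethylsilyl)oxy]-1,2,2-trimethylcyclopentyl]ethan-1-one; 17 (2E,6E)-8-bromo-3,7-dimethylocta-2,6-dien-1-yl acetate
Product: 19 (2E,6E)-10-[(1S,3S,5R)-3-bromo-5-[(tert-butyldimethylsilyl)oxy]-1,2,2-trimethylcyclopentyl]-3,7-dimethyl-10-oxodeca-2,6-dien-1-yl acetate, via lithium enolate 18 (not isolated)
Conditions: LDA (1.05 equiv), THF, −78 °C; then 17, DMPU, −78 → −30 °C
Reagents that add atoms: none
Why: Ketone enolate alkylation: the methyl group is the only enolisable position of 14, so a single lithium enolate forms and is alkylated by the primary allylic bromide in an SN2 reaction that makes C3–C4 and keeps both (E)-olefins. The C3' bromide is on the same face as the enolate arm and cannot be displaced from the back.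

Step 13
Reactants: 19 (2E,6E)-10-[(1S,3S,5R)-3-bromo-5-[(tert-butyldimethylsilyl)oxy]-1,2,2-trimethylcyclopentyl]-3,7-dimethyl-10-oxodeca-2,6-dien-1-yl acetate
Product: 20 (4E,8E)-1-[(1S,3S,5R)-3-bromo-5-[(tert-butyldimethylsilyl)oxy]-1,2,2-trimethylcyclopentyl]-10-hydroxy-4,8-dimethyldeca-4,8-dien-1-one
Conditions: K2CO3 (cat.), MeOH, 0 °C → rt
Reagents that add atoms: none
Why: Base-catalysed transesterification removes the acetate; the silyl ether, the ketone and the neopentyl bromide are stable to catalytic carbonate in methanol.

Step 14
Reactants: 20 (4E,8E)-1-[(1S,3S,5R)-3-bromo-5-[(tert-butyldimethylsilyl)oxy]-1,2,2-trimethylcyclopentyl]-10-hydroxy-4,8-dimethyldeca-4,8-dien-1-one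
Product: 22 (4E,8E)-1-[(1S,3S,5R)-3-bromo-5-[(tert-butyldimethylsilyl)oxy]-1,2,2-trimethylcyclopentyl]-10-chloro-4,8-dimethyldeca-4,8-dien-1-one, via allylic mesylate 21 (not isolated)
Conditions: MsCl, LiCl, 2,4,6-collidine, DMF, 0 °C
Reagents that add atoms: lithium chloride, [Li+].[Cl-]; methanesulfonyl chloride, CS(Cl)(=O)=O
Why: Mesylation and in situ chloride displacement convert the primary allylic alcohol into the primary chloride by SN2, without SN2' transposition or E/Z isomerisation.

Step 15
Reactants: 22 (4E,8E)-1-[(1S,3S,5R)-3-bromo-5-[(tert-butyldimethylsilyl)oxy]-1,2,2-trimethylcyclopentyl]-10-chloro-4,8-dimethyldeca-4,8-dien-1-one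
Product: 24 (1S,3E,7E)-1-[(1S,3S,5R)-3-bromo-5-[(tert-butyldimethylsilyl)oxy]-1,2,2-trimethylcyclopentyl]-4,8-dimethylcyclodeca-3,7-dien-1-ol, via allylbarium chloride 23 (not isolated)
Conditions: active barium (BaI2, lithium biphenylide, THF, rt), then −78 °C, slow addition of 22 (final 0.005 M), −78 → −60 °C; aq. NH4Cl
Reagents that add atoms: none
Why: Barbier-type carbonyl allylation with an allylbarium, a reagent class that adds to ketones at its α-carbon with retention of olefin geometry; the branched mode is also closed off because it would build an eight-membered ring containing an (E)-olefin. With the non-chelating silyl ether the carbonyl oxygen should turn away from the C5'–O bond towards C2', the C3 chain should lie on the C5' side, and C1 should add from the open side over the C1' methyl, which gives (S)-C2. Slow addition keeps the allylbarium dilute so that it is consumed by its own ketone.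

Step 16
Reactants: 24 (1S,3E,7E)-1-[(1S,3S,5R)-3-bromo-5-[(tert-butyldimethylsilyl)oxy]-1,2,2-trimethylcyclopentyl]-4,8-dimethylcyclodeca-3,7-dien-1-ol
Product: 25 (1S,3E,7E)-1-[(1S,3S,5R)-3-bromo-5-hydroxy-1,2,2-trimethylcyclopentyl]-4,8-dimethylcyclodeca-3,7-dien-1-ol
Conditions: TBAF, THF, 40 °C
Reagents that add atoms: none
Why: Fluoride cleaves the hindered secondary silyl ether without acid, which the transannularly reactive 1,5-diene would not tolerate.

Step 17
Reactants: 25 (1S,3E,7E)-1-[(1S,3S,5R)-3-bromo-5-hydroxy-1,2,2-trimethylcyclopentyl]-4,8-dimethylcyclodeca-3,7-dien-1-ol; 26 2,2-dimethoxypropane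
Product: 27 acetonide of 25 (2,2-dimethyl-1,3-dioxane joining the C5' and C2 oxygens, cis-fused to ring C and spiro to the (3E,7E)-cyclodecadiene)
Conditions: 26, PPTS (cat.), CH2Cl2, 0 °C → rt; K2CO3 quench
Reagents that add atoms: none
Why: Mild acid-catalysed transketalisation ties the cis-disposed C5' and C2 hydroxyls into a 1,3-dioxane. This masks both nucleophilic oxygens for step 18 and makes ring C and the C2 oxygen one rigid substituent whose carbon arm prefers the equatorial position.

Step 18
Reactants: 27 acetonide of 25
Product: 28 acetonide of (2S,4aR,5R)-5-bromo-2-[(1S,3S,5R)-3-bromo-5-hydroxy-1,2,2-trimethylcyclopentyl]-4a,8-dimethyl-1,2,3,4,4a,5,6,7-octahydronaphthalen-2-ol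
Conditions: BDSB (Et2SBr·SbCl5Br, 1.1 equiv), MeNO2, −25 °C, 5 min; aq. NaHCO3/Na2SO3
Reagents that add atoms: bromodiethylsulfonium bromopentachloroantimonate (BDSB), CC[S+](Br)CC.Cl[Sb-](Cl)(Cl)(Cl)(Cl)Br
Why: BDSB transfers Br+ to the C4a=C5 olefin from the outer face of the ring; in the crossed chair–chair conformer C8a attacks C4a from inside the ring anti to bromine, forming C4a–C8a and C5–Br, and the tertiary C8 cation then loses the C8a proton. The closest known reaction type is the electrophile-initiated (proton, epoxide or N-bromosuccinimide) transannular cyclisation of (E,E)-cyclodeca-1,5-dienes of the germacrene class to eudesmanes, here combined with BDSB-initiated cation–olefin bromocyclisation. The one new C–C bond closes ring B in the 6-endo and ring A in the 6-exo sense. C5 and C4a are set together by anti addition across the (E)-olefin (equatorial bromide, axial methyl, cis to each other), and their sense relative to C2 follows from the chair in which ring C is equatorial and the ketal oxygen axial. Because C8a is sp2 in 28, the ring fusion is not yet defined at this stage; it is completed when C8a is oxygenated in steps 20 and 21. Site selectivity between the two trisubstituted olefins is needed: only a bromonium ion on C4a=C5 can be opened in the Markovnikov sense with six-membered ring formation, and C8=C8a is the more shielded and less electron-rich olefin next to the ketal carbon, so reversible bromonium formation should funnel into the productive path. The acetonide keeps both oxygens from capturing the bromonium ion or the cations.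

Step 19
Reactants: 28 acetonide of the bromo-octalin diol
Product: 29 (2S,4aR,5R)-5-bromo-2-[(1S,3S,5R)-3-bromo-5-hydroxy-1,2,2-trimethylcyclopentyl]-4a,8-dimethyl-1,2,3,4,4a,5,6,7-octahydronaphthalen-2-ol
Conditions: p-TsOH·H2O (cat.), MeOH, 40 °C
Reagents that add atoms: none
Why: Acid-catalysed transketalisation in methanol releases the 1,3-diol. The same acid should move any olefin isomers left by the proton loss of step 18 into the tetrasubstituted C8=C8a position, the thermodynamic one.

Step 20
Reactants: 29 (2S,4aR,5R)-5-bromo-2-[(1S,3S,5R)-3-bromo-5-hydroxy-1,2,2-trimethylcyclopentyl]-4a,8-dimethyl-1,2,3,4,4a,5,6,7-octahydronaphthalen-2-ol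
Product: 30 (2S,4aR,5R,8R,8aS)-5-bromo-2-[(1S,3S,5R)-3-bromo-5-hydroxy-1,2,2-trimethylcyclopentyl]-8,8a-epoxy-4a,8-dimethyldecahydronaphthalen-2-ol
Conditions: VO(acac)2 (5 mol %), t-BuOOH, CH2Cl2, 0 °C → rt
Reagents that add atoms: tert-butyl hydroperoxide, CC(C)(C)OO
Why: Vanadium-catalysed hydroxyl-directed epoxidation: the axial homoallylic C2 hydroxyl delivers oxygen to the α face of C8=C8a, which is also the face left open by the axial C4a methyl. This sets C8a with its oxygen trans to the angular methyl.

Step 21
Reactants: 30 (2S,4aR,5R,8R,8aS)-5-bromo-2-[(1S,3S,5R)-3-bromo-5-hydroxy-1,2,2-trimethylcyclopentyl]-8,8a-epoxy-4a,8-dimethyldecahydronaphthalen-2-ol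
Product: 31 (2S,4aR,5R,8S,8aS)-5-bromo-2-[(1S,3S,5R)-3-bromo-5-hydroxy-1,2,2-trimethylcyclopentyl]-4a,8-dimethyloctahydronaphthalene-2,8,8a(1H)-triol
Conditions: HClO4 (cat., aq.), THF/H2O (3:1), 0 °C → rt
Reagents that add atoms: water, O
Why: Acid-catalysed epoxide hydrolysis: water opens the protonated epoxide at C8 from the β face in the trans-diaxial sense (Fürst–Plattner rule), which inverts C8 and leaves the C8a oxygen in place. Attack at C8a is blocked by the adjacent quaternary C4a and would give a cis-fused, diequatorial product.

Compound list
1 | 2-methylcyclopent-2-en-1-one | CC1=CCCC1=O | starting material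
2 | (1R)-1,2-dimethylcyclopent-2-en-1-ol | CC1=CCC[C@@]1(C)O | intermediate
3 | (3S)-3-bromo-2,2-dimethylcyclopentan-1-one | CC1(C)[C@@H](Br)CCC1=O | intermediate
4 | lithium (4S)-4-bromo-5,5-dimethylcyclopent-1-en-1-olate (not isolated) | CC1(C)[C@@H](Br)CC=C1O[Li] | intermediate
5 | (4S)-4-bromo-5,5-dimethylcyclopent-1-en-1-yl trifluoromethanesulfonate | CC1(C)[C@@H](Br)CC=C1OS(=O)(=O)C(F)(F)F | intermediate
6 | (4S)-4-bromo-1-(1-ethoxyethenyl)-5,5-dimethylcyclopent-1-ene (not isolated) | CC1(C)[C@@H](Br)CC=C1C(=C)OCC | intermediate
7 | 1-[(4S)-4-bromo-5,5-dimethylcyclopent-1-en-1-yl]ethan-1-one | CC1(C)[C@@H](Br)CC=C1C(C)=O | intermediate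
8 | 1-[(3S)-3-bromo-2,2-dimethyl-5-(4,4,5,5-tetramethyl-1,3,2-dioxaborolan-2-yl)cyclopentyl]ethan-1-one, boron trans to bromine and trans to acetyl (not isolated) | CC1(C)[C@@H](Br)C[C@H](B2OC(C)(C)C(C)(C)O2)[C@H]1C(C)=O | intermediate
9 | 1-[(1S,3S,5S)-3-bromo-5-hydroxy-2,2-dimethylcyclopentyl]ethan-1-one | CC1(C)[C@@H](Br)C[C@H](O)[C@H]1C(C)=O | intermediate
10 | (4S)-2-acetyl-4-bromo-3,3-dimethylcyclopentan-1-one (keto–enol mixture, C2 not fixed) | CC1(C)[C@@H](Br)CC(=O)C1C(C)=O | intermediate
11 | sodium enolate of 10 (not isolated) | CC1(C)[C@@H](Br)CC(O[Na])=C1C(C)=O | intermediate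
12 | (2R,4S)-2-acetyl-4-bromo-2,3,3-trimethylcyclopentan-1-one | CC1(C)[C@@H](Br)CC(=O)[C@@]1(C)C(C)=O | intermediate
13 | 1-[(1S,3S,5R)-3-bromo-5-hydroxy-1,2,2-trimethylcyclopentyl]ethan-1-one | CC1(C)[C@@H](Br)C[C@@H](O)[C@@]1(C)C(C)=O | intermediate
14 | 1-[(1S,3S,5R)-3-bromo-5-[(tert-butyldimethylsilyl)oxy]-1,2,2-trimethylcyclopentyl]ethan-1-one | CC1(C)[C@@H](Br)C[C@@H](O[Si](C)(C)C(C)(C)C)[C@@]1(C)C(C)=O | intermediate
15 | geranyl acetate | CC(C)=CCC/C(C)=C/COC(C)=O | starting material
16 | (2E,6E)-8-hydroxy-3,7-dimethylocta-2,6-dien-1-yl acetate | OC/C(C)=C/CC/C(C)=C/COC(C)=O | intermediate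
17 | (2E,6E)-8-bromo-3,7-dimethylocta-2,6-dien-1-yl acetate | BrC/C(C)=C/CC/C(C)=C/COC(C)=O | intermediate
18 | lithium enolate of 14 at the acetyl methyl group (not isolated) | CC1(C)[C@@H](Br)C[C@@H](O[Si](C)(C)C(C)(C)C)[C@@]1(C)C(=C)O[Li] | intermediate
19 | (2E,6E)-10-[(1S,3S,5R)-3-bromo-5-[(tert-butyldimethylsilyl)oxy]-1,2,2-trimethylcyclopentyl]-3,7-dimethyl-10-oxodeca-2,6-dien-1-yl acetate | CC1(C)[C@@H](Br)C[C@@H](O[Si](C)(C)C(C)(C)C)[C@@]1(C)C(=O)CC/C(C)=C/CC/C(C)=C/COC(C)=O | intermediate
20 | (4E,8E)-1-[(1S,3S,5R)-3-bromo-5-[(tert-butyldimethylsilyl)oxy]-1,2,2-trimethylcyclopentyl]-10-hydroxy-4,8-dimethyldeca-4,8-dien-1-one | CC1(C)[C@@H](Br)C[C@@H](O[Si](C)(C)C(C)(C)C)[C@@]1(C)C(=O)CC/C(C)=C/CC/C(C)=C/CO | intermediate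
21 | methanesulfonate of 20 (not isolated) | CC1(C)[C@@H](Br)C[C@@H](O[Si](C)(C)C(C)(C)C)[C@@]1(C)C(=O)CC/C(C)=C/CC/C(C)=C/COS(C)(=O)=O | intermediate
22 | (4E,8E)-1-[(1S,3S,5R)-3-bromo-5-[(tert-butyldimethylsilyl)oxy]-1,2,2-trimethylcyclopentyl]-10-chloro-4,8-dimethyldeca-4,8-dien-1-one | CC1(C)[C@@H](Br)C[C@@H](O[Si](C)(C)C(C)(C)C)[C@@]1(C)C(=O)CC/C(C)=C/CC/C(C)=C/CCl | intermediate
23 | allylbarium chloride from 22, barium on C1 (not isolated) | CC1(C)[C@@H](Br)C[C@@H](O[Si](C)(C)C(C)(C)C)[C@@]1(C)C(=O)CC/C(C)=C/CC/C(C)=C/C[Ba]Cl | intermediate
24 | (1S,3E,7E)-1-[(1S,3S,5R)-3-bromo-5-[(tert-butyldimethylsilyl)oxy]-1,2,2-trimethylcyclopentyl]-4,8-dimethylcyclodeca-3,7-dien-1-ol | CC1(C)[C@@H](Br)C[C@@H](O[Si](C)(C)C(C)(C)C)[C@@]1(C)[C@]1(O)CC/C(C)=C/CC/C(C)=C/C1 | intermediate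
25 | (1S,3E,7E)-1-[(1S,3S,5R)-3-bromo-5-hydroxy-1,2,2-trimethylcyclopentyl]-4,8-dimethylcyclodeca-3,7-dien-1-ol | CC1(C)[C@@H](Br)C[C@@H](O)[C@@]1(C)[C@]1(O)CC/C(C)=C/CC/C(C)=C/C1 | intermediate
26 | 2,2-dimethoxypropane | COC(C)(C)OC | starting material
27 | acetonide of 25 (precursor of the key step) | CC1(C)[C@@H](Br)C[C@H]2OC(C)(C)O[C@]3(CC/C(C)=C/CC/C(C)=C/C3)[C@@]12C | intermediate
28 | acetonide of 29 (product of the key step; 4aR,5R, C8=C8a olefin) | CC1(C)[C@@H](Br)C[C@H]2OC(C)(C)O[C@]3(CC[C@@]4(C)[C@H](Br)CCC(C)=C4C3)[C@@]12C | intermediate
29 | (2S,4aR,5R)-5-bromo-2-[(1S,3S,5R)-3-bromo-5-hydroxy-1,2,2-trimethylcyclopentyl]-4a,8-dimethyl-1,2,3,4,4a,5,6,7-octahydronaphthalen-2-ol | CC1(C)[C@@H](Br)C[C@@H](O)[C@@]1(C)[C@]1(O)CC[C@@]2(C)[C@H](Br)CCC(C)=C2C1 | intermediate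
30 | (2S,4aR,5R,8R,8aS)-5-bromo-2-[(1S,3S,5R)-3-bromo-5-hydroxy-1,2,2-trimethylcyclopentyl]-8,8a-epoxy-4a,8-dimethyldecahydronaphthalen-2-ol (α-epoxide) | CC1(C)[C@@H](Br)C[C@@H](O)[C@@]1(C)[C@]1(O)CC[C@@]2(C)[C@H](Br)CC[C@@]3(C)O[C@@]23C1 | intermediate
31 | (2S,4aR,5R,8S,8aS)-5-bromo-2-[(1S,3S,5R)-3-bromo-5-hydroxy-1,2,2-trimethylcyclopentyl]-4a,8-dimethyloctahydronaphthalene-2,8,8a(1H)-triol | CC1(C)[C@@H](Br)C[C@@H](O)[C@@]1(C)[C@]1(O)CC[C@@]2(C)[C@H](Br)CC[C@](C)(O)[C@]2(O)C1 | target

Total step count: 21. Longest linear sequence: 19 steps (steps 1–9 and 12–21); steps 10 and 11 form the side branch to 17.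

Least certain steps

Step 18 (key step). The likeliest failures are bromonium formation at the C8=C8a olefin followed by capture by the ketal oxygen, folding through the conformer with ring C axial (wrong face relative to C2), scatter in the final proton loss, and cleavage of the acetonide by the acid set free. All arise because two similar olefins and two chair folds compete in a ring that has never been tested with this reagent. Fallback: replace the bromonium donor by a mercury electrophile and introduce bromine in a second step. Starting from 27, Hg(OTf)2 as its N,N-dimethylaniline complex (MeNO2, −20 °C, then aqueous NaBr) should give the C5 bromomercury octalin acetonide F1 by the same transannular closure under milder, less acidic conditions. Bromine in pyridine at 0 °C in the dark then replaces mercury by bromine with retention, returning to the route at 28.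

Step 15. The ring closure may fail through intermolecular coupling, through electron transfer from active barium to the C3' bromide or the ketone, through enolisation of the ketone by the allylbarium, or through loss of regio- and geometric integrity if warming is needed. Chelation of barium between the carbonyl and the C5' oxygen would also turn the addition to the other carbonyl face. Fallback: change metal and mechanism. From alcohol 20, CBr4/PPh3 gives the allylic bromide F2, and CrCl2 in THF at high dilution (Nozaki–Hiyama cyclisation) closes the same bond through a trivalent allylchromium that does not reduce alkyl bromides or ketones. Its branched mode is geometrically closed, so the linear mode should lead back to 24.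

Step 2. The bromonium ion may be captured by the hydroxyl (epoxy bromide formation) instead of triggering the methyl shift. If that epoxide rearranges later it gives the enantiomeric ketone, so enantiomeric purity would erode; allylic bromination is a further drain. Fallback: make the C–Br bond by substitution on the simplest possible substrate. This fallback replaces steps 1 and 2, so it does not set out from a numbered compound but from commercial 2,2-dimethylcyclopentane-1,3-dione F3. Asymmetric transfer hydrogenation (RuCl(p-cymene)(TsDPEN), HCO2H/Et3N, catalyst enantiomer chosen for the R alcohol) gives (3R)-3-hydroxy-2,2-dimethylcyclopentan-1-one F4, and Appel bromination (CBr4, PPh3) with inversion comes back to the route at 3.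

Step 7. Facial selectivity rests on a remote bromide and may be poor, and O-methylation can compete because the carbon terminus is neopentyl; excess base would also strip HBr from the product. Fallback: change from substrate control to reagent control. From 10, asymmetric phase-transfer methylation (chiral N-spiro binaphthyl quaternary ammonium bromide, MeI, solid K2CO3, toluene, −20 °C), with the catalyst enantiomer matched to the substrate bias, should lead to 12; this fallback makes no new compound (F0).

Step 17. The acid may start a proton-initiated transannular cyclisation or olefin isomerisation of the diene, and ketalisation of a tertiary/secondary 1,3-diol into a heavily substituted dioxane may be slow. Fallback: change the protecting group and avoid acid altogether. From 25, tBu2Si(OTf)2 and 2,6-lutidine give the di-tert-butylsilylene diene F5. BDSB cyclisation as in step 18 gives the silylene octalin F6, and HF·pyridine in THF removes the silylene, returning to the route at 29 (steps 17–19 are replaced).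

Further compounds
F1 | step 18 | C5 bromomercury analogue of 28 (acetonide, HgBr equatorial at C5) | CC1(C)[C@@H](Br)C[C@H]2OC(C)(C)O[C@]3(CC[C@@]4(C)[C@H]([Hg]Br)CCC(C)=C4C3)[C@@]12C
F2 | step 15 | (4E,8E)-10-bromo-1-[(1S,3S,5R)-3-bromo-5-[(tert-butyldimethylsilyl)oxy]-1,2,2-trimethylcyclopentyl]-4,8-dimethyldeca-4,8-dien-1-one | CC1(C)[C@@H](Br)C[C@@H](O[Si](C)(C)C(C)(C)C)[C@@]1(C)C(=O)CC/C(C)=C/CC/C(C)=C/CBr
F3 | step 2 | 2,2-dimethylcyclopentane-1,3-dione | CC1(C)C(=O)CCC1=O
F4 | step 2 | (3R)-3-hydroxy-2,2-dimethylcyclopentan-1-one | CC1(C)[C@H](O)CCC1=O
F0 | step 7 | none | none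
F5 | step 17 | di-tert-butylsilylene derivative of 25 | CC1(C)[C@@H](Br)C[C@H]2O[Si](C(C)(C)C)(C(C)(C)C)O[C@]3(CC/C(C)=C/CC/C(C)=C/C3)[C@@]12C
F6 | step 17 | di-tert-butylsilylene derivative of 29 | CC1(C)[C@@H](Br)C[C@H]2O[Si](C(C)(C)C)(C(C)(C)C)O[C@]3(CC[C@@]4(C)[C@H](Br)CCC(C)=C4C3)[C@@]12C
A1 | alternative 1 | 3-[(triisopropylsilyl)oxy]-4,4,5-trimethyl-5-(2-methyl-1,3-dioxolan-2-yl)cyclopentan-1-one | CC1(C)[C@H](O[Si](C(C)C)(C(C)C)C(C)C)CC(=O)[C@@]1(C)C1(C)OCCO1
A2 | alternative 2 | 3-[(tert-butyldimethylsilyl)oxy]-1,2,2-trimethyl-6-oxabicyclo[3.2.0]heptan-7-one (cis-fused β-lactone) | CC1(C)[C@H](O[Si](C)(C)C(C)(C)C)C[C@H]2OC(=O)[C@@]12C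
A3 | alternative 3 | 1-[(1S,3S,5R)-3-bromo-5-hydroxy-1,2,2-trimethylcyclopentyl]ethan-1-one | CC1(C)[C@@H](Br)C[C@@H](O)[C@@]1(C)C(C)=O
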